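The ring is numbered C1 (bears C7H2–O-tiglate), C2 (alkene CH), C3 (O-tiglate), C4 (isopropyl), C5 (OAc), C6 (C=O). The plan cuts C3–C4 and C5–C6 of this cyclohexenone ring. A catalytic enantioselective endo Diels–Alder reaction closes the carbocycle and fixes C3, C4 and C5 together. It exploits the C1=C2 alkene flanked by the cis C3–O/C4 and trans C4/C5–O triad, with the C4 isopropyl carried as an acetyl group. The precursors are an E-1-tigloyloxy-3-(tigloyloxymethyl)buta-1,3-diene and E-4-acetoxybut-3-en-2-one. They already hold all three esters, so only acetyl-to-isopropyl conversion and oxidation of C6H2 follow.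

Key step: step 5

Assumption: the facial sense is assigned from the usual picture of an s-trans enone held on boron with an α-C–H···O contact above one phenyl group, which points to the (S)-prolinol-derived catalyst for Si-face attack at the acetyl-bearing carbon; the (R)-catalyst would be taken if the sense proved opposite.

Step 1
Reactants: 1 prop-2-yn-1-ol (propargyl alcohol); 2 tiglic acid, (E)-2-methylbut-2-enoic acid
Product: 3 prop-2-yn-1-yl tiglate
Conditions: DCC, DMAP (cat.), CH2Cl2, 0 °C to rt
Reagents that add atoms: none
Why: Steglich esterification, a carbodiimide-driven and DMAP-catalysed acyl transfer to a primary alcohol under neutral conditions, should leave the E tiglate alkene and the terminal alkyne untouched, and no stereocentre is involved.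

Step 2
Reactants: 2 tiglic acid; 4 vinyl acetate
Product: 5 vinyl tiglate
Conditions: Pd(OAc)2 (cat.), KOH (cat.), neat 4 (large excess), rt
Reagents that add atoms: none
Why: Pd(OAc)2-catalysed transvinylation (vinyl interchange) moves the vinyl group from acetate to tiglate by reversible acyloxypalladation and loss of acetate, the excess of vinyl acetate drives the equilibrium, and the trisubstituted tiglate alkene does not take part.

Step 3
Reactants: 3 prop-2-yn-1-yl tiglate; 5 vinyl tiglate
Product: 6 (1E)-3-(tigloyloxymethyl)buta-1,3-dien-1-yl tiglate
Conditions: second-generation Grubbs catalyst RuCl2(=CHPh)(PCy3)(H2IMes) (5 mol%), 5 (excess), toluene, 80 °C; chromatography on Et3N-washed silica gel to take the E isomer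
Reagents that add atoms: none
Why: Enyne cross-metathesis of a terminal alkyne with a vinyl ester should join the acyloxy-bearing CH to the alkyne terminus and the methylene to the internal carbon, giving the 1-acyloxy-3-substituted 1,3-diene with every atom of both partners retained, while the trisubstituted, electron-poor tiglate alkenes stay out of the metathesis and no stereocentre is formed.

Step 4
Reactants: 7 but-3-yn-2-one; 8 acetic acid
Product: 9 (E)-4-acetoxybut-3-en-2-one
Conditions: DABCO (cat.), CH2Cl2, 0 °C to rt
Reagents that add atoms: none
Why: Amine-catalysed conjugate addition of a carboxylic acid to an ynone should proceed by DABCO addition to the alkyne terminus and addition–elimination by acetate, giving the more stable E β-acetoxy enone, with no stereocentre formed.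

Step 5
Reactants: 6 (1E)-3-(tigloyloxymethyl)buta-1,3-dien-1-yl tiglate; 9 (E)-4-acetoxybut-3-en-2-one
Product: 10 [(3S,4R,5S)-5-acetoxy-4-acetyl-3-(tigloyloxy)cyclohex-1-en-1-yl]methyl tiglate (overview numbering; C3–O cis to C4–acetyl, C5–OAc trans to it)
Conditions: (S)-3,3-diphenyl-1-(o-tolyl)tetrahydro-1H,3H-pyrrolo[1,2-c][1,3,2]oxazaborole [from (S)-α,α-diphenylprolinol and o-tolylboronic acid] (20 mol%), HNTf2 (18 mol%), CH2Cl2, −78 to −40 °C
Reagents that add atoms: none
Why: The cationic boron Lewis acid binds the acetyl oxygen of 9 and lowers its LUMO, and a concerted, asynchronous [4+2] cycloaddition follows in which the nucleophilic diene terminus C6 bonds to the acetoxy-bearing β-carbon (C5) ahead of C3–C4 bonding; the closest known reaction type is the chiral oxazaborolidinium-catalysed endo Diels–Alder reaction of 1-oxygenated dienes with acyclic E-enones. The six-membered ring is closed by intermolecular [4π+2π] cycloaddition, both σ-bonds (C3–C4 and C5–C6) forming suprafacially on each partner. C3 is set relative to C4 by the E geometry of the dienyl ester together with endo placement of the boron-bound acetyl group (C3–O cis to C4–acetyl), C5 is set relative to C4 by the E geometry of the dienophile (C5–OAc trans), and the absolute configuration is set at C4 by the catalyst, one phenyl group of which covers a face of the bound s-trans enone so that the diene adds to the Si face of the acetyl-bearing carbon. The step needs regio-, endo- and face-selectivity: regiochemistry is secured by the 1-acyloxy and 3-alkyl donors of 6, which both enlarge the coefficient at C6, endo selectivity by the Lewis-acid-bound carbonyl, and chemoselectivity by the tiglate alkenes being trisubstituted and electron-poor, hence inert as dienophiles. Any Z isomer of 6 that remains has a strained s-cis form and should stay behind unreacted.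

Step 6
Reactants: 10 [(3S,4R,5S)-5-acetoxy-4-acetyl-3-(tigloyloxy)cyclohex-1-en-1-yl]methyl tiglate
Product: 11 [(3S,4R,5S)-5-acetoxy-4-(prop-1-en-2-yl)-3-(tigloyloxy)cyclohex-1-en-1-yl]methyl tiglate
Conditions: Zn, CH2Br2, TiCl4 (reagent pre-formed and aged in THF), then 10, CH2Cl2, 0 °C to rt
Reagents that add atoms: dibromomethane, BrCBr
Why: Takai–Lombardo methylenation uses a non-basic zinc–titanium methylene reagent that attacks ketones far faster than esters, so the C4 acetyl group should become isopropenyl without enolisation, hence without C4 epimerisation or β-elimination of the C3 and C5 acyloxy groups, and the three esters and the alkenes are left alone.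

Step 7
Reactants: 11 [(3S,4R,5S)-5-acetoxy-4-(prop-1-en-2-yl)-3-(tigloyloxy)cyclohex-1-en-1-yl]methyl tiglate
Product: 12 [(3S,4R,5S)-5-acetoxy-4-isopropyl-3-(tigloyloxy)cyclohex-1-en-1-yl]methyl tiglate
Conditions: H2 (1 atm), RhCl(PPh3)3 (10 mol%), benzene, rt
Reagents that add atoms: none
Why: Homogeneous hydrogenation with RhCl(PPh3)3 should reduce the unhindered 1,1-disubstituted isopropenyl alkene much faster than the trisubstituted C1=C2 and the trisubstituted, conjugated tiglate alkenes, and since isopropyl is not stereogenic no new stereocentre arises and C3, C4 and C5 are untouched.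

Step 8
Reactants: 12 [(3S,4R,5S)-5-acetoxy-4-isopropyl-3-(tigloyloxy)cyclohex-1-en-1-yl]methyl tiglate
Product: 13 [(3S,4S,5R)-5-acetoxy-4-isopropyl-6-oxo-3-(tigloyloxy)cyclohex-1-en-1-yl]methyl tiglate (target; same spatial arrangement as 12, the descriptors at C4 and C5 change only through the new C6 carbonyl)
Conditions: CrO3, 3,5-dimethylpyrazole, CH2Cl2, −20 °C
Reagents that add atoms: chromium trioxide, O=[Cr](=O)=O
Why: Allylic oxidation of a cycloalkene methylene to the enone with the CrO3–3,5-dimethylpyrazole complex should strike C6H2, the only allylic position without an acyloxy substituent (C3–H and C7H2 are deactivated by their ester oxygens), giving the C6 ketone conjugated with C1=C2 under neutral, cold conditions that leave the esters and the now α-placed C5 stereocentre intact.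

Compound list
1 | prop-2-yn-1-ol (propargyl alcohol) | C#CCO | starting material
2 | tiglic acid, (E)-2-methylbut-2-enoic acid | C/C=C(\C)C(=O)O | starting material
3 | prop-2-yn-1-yl tiglate | C/C=C(\C)C(=O)OCC#C | intermediate
4 | vinyl acetate | C=COC(C)=O | starting material
5 | vinyl tiglate | C/C=C(\C)C(=O)OC=C | intermediate
6 | (1E)-3-(tigloyloxymethyl)buta-1,3-dien-1-yl tiglate | C/C=C(\C)C(=O)OCC(=C)/C=C/OC(=O)/C(C)=C/C | intermediate
7 | but-3-yn-2-one | CC(=O)C#C | starting material
8 | acetic acid | CC(=O)O | starting material
9 | (E)-4-acetoxybut-3-en-2-one | CC(=O)/C=C/OC(C)=O | intermediate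
10 | [(3S,4R,5S)-5-acetoxy-4-acetyl-3-(tigloyloxy)cyclohex-1-en-1-yl]methyl tiglate | C/C=C(\C)C(=O)OCC1=C[C@H](OC(=O)/C(C)=C/C)[C@H](C(C)=O)[C@@H](OC(C)=O)C1 | intermediate
11 | [(3S,4R,5S)-5-acetoxy-4-(prop-1-en-2-yl)-3-(tigloyloxy)cyclohex-1-en-1-yl]methyl tiglate | C/C=C(\C)C(=O)OCC1=C[C@H](OC(=O)/C(C)=C/C)[C@H](C(C)=C)[C@@H](OC(C)=O)C1 | intermediate
12 | [(3S,4R,5S)-5-acetoxy-4-isopropyl-3-(tigloyloxy)cyclohex-1-en-1-yl]methyl tiglate | C/C=C(\C)C(=O)OCC1=C[C@H](OC(=O)/C(C)=C/C)[C@H](C(C)C)[C@@H](OC(C)=O)C1 | intermediate
13 | [(3S,4S,5R)-5-acetoxy-4-isopropyl-6-oxo-3-(tigloyloxy)cyclohex-1-en-1-yl]methyl tiglate | C/C=C(\C)C(=O)OCC1=C[C@H](OC(=O)/C(C)=C/C)[C@H](C(C)C)[C@@H](OC(C)=O)C1=O | target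

Total step count: 8.
Longest linear sequence: 6 steps (steps 1, 3, 5, 6, 7, 8).

Steps most likely to fail

Step 5. The ester carbonyls of both partners may compete with the ketone for the boron centre, and the β-acetoxy group damps the enone, so turnover may be slow and facial discrimination weak. The strongly acidic catalyst may also provoke loss of acetic or tiglic acid from the adduct. Fallback, setting out from 6 and 9: the cycloaddition is run without a chiral catalyst (toluene, 80 °C, trace of hydroquinone, or ZnBr2 in CH2Cl2 at low temperature), where the endo rule and the E geometries should still give the correct relative configuration as the racemic adduct F1. The enantiomers are then separated by preparative chromatography on a chiral stationary phase (amylose tris(3,5-dimethylphenylcarbamate)); the unwanted enantiomer F2 is set aside and the route is rejoined at 10.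

Step 8. Oxygen may be delivered with allylic transposition (to C2, with the alkene moving to C1=C6), or the reaction may stall on this electron-poor alkene and begin to attack the tiglate methyl groups. Fallback, setting out from 12: SeO2 (cat.) with t-BuOOH in CH2Cl2 at rt should hydroxylate by an ene reaction and [2,3]-sigmatropic shift, which returns the alkene to C1=C2 and favours the ring methylene next to the more substituted alkene carbon. This gives the C6 allylic alcohol F3 as a mixture of C6 epimers. Immediate oxidation with Dess–Martin periodinane (NaHCO3, CH2Cl2) removes that centre and rejoins the route at 13.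

Step 6. The β,β′-diacyloxy ketone may lose acetic or tiglic acid under the Lewis-acidic titanium reagent (ultimately aromatising), or the hindered carbonyl may react sluggishly. Fallback, setting out from 10: a Peterson olefination in two stages. Me3SiCH2MgCl with CeCl3 in THF at −78 °C, a weakly basic organocerium reagent, should add to the ketone in preference to the esters and give the β-hydroxysilane F4. HF·pyridine in MeCN at 0 °C should then eliminate silanol regiospecifically to the 1,1-disubstituted alkene, rejoining the route at 11.

Further compounds
F1 | step 5 | racemic [5-acetoxy-4-acetyl-3-(tigloyloxy)cyclohex-1-en-1-yl]methyl tiglate, relative configuration as in 10 | C/C=C(\C)C(=O)OCC1=CC(OC(=O)/C(C)=C/C)C(C(C)=O)C(OC(C)=O)C1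
F2 | step 5 | [(3R,4S,5R)-5-acetoxy-4-acetyl-3-(tigloyloxy)cyclohex-1-en-1-yl]methyl tiglate, the enantiomer of 10 | C/C=C(\C)C(=O)OCC1=C[C@@H](OC(=O)/C(C)=C/C)[C@@H](C(C)=O)[C@H](OC(C)=O)C1
F3 | step 8 | [(3S,4S,5R)-5-acetoxy-6-hydroxy-4-isopropyl-3-(tigloyloxy)cyclohex-1-en-1-yl]methyl tiglate, C6 epimers | C/C=C(\C)C(=O)OCC1=C[C@H](OC(=O)/C(C)=C/C)[C@H](C(C)C)[C@@H](OC(C)=O)C1O
F4 | step 6 | [(3S,4R,5S)-5-acetoxy-4-[2-hydroxy-1-(trimethylsilyl)propan-2-yl]-3-(tigloyloxy)cyclohex-1-en-1-yl]methyl tiglate, carbinol epimers | C/C=C(\C)C(=O)OCC1=C[C@H](OC(=O)/C(C)=C/C)[C@H](C(C)(O)C[Si](C)(C)C)[C@@H](OC(C)=O)C1
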